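**Retrosynthetic overview**

- The target is the (3R,4R)-trans-α,β-dibenzyl-γ-butyrolactone. Its last operations are C–S/O–benzyl hydrogenolysis and, before that, reductive excision of a menthyloxy group from C5.
- Key disconnection: the bond between the benzylic carbon of the 4-hydroxy-3,5-dimethoxyphenyl ring and C4 of the lactone, made in the same flask as the C3–CH2(3,4,5-trimethoxyphenyl) bond by a three-component Michael addition/enolate alkylation. The benzylic carbon is carried at the aldehyde oxidation level as a 2-aryl-1,3-dithiane anion (polarity reversal), so two electrophilic carbons are joined.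
- Enabling feature: C4 is the β-carbon of the C2(=O)–C3 unit of the lactone ring, so at the butenolide stage it is a Michael terminus and C3 emerges as the enolate. C5 can carry a removable alkoxy stereocentre that steers both new centres. The aryl ring on the benzylic carbon stabilises the dithiane anion.
- Rings: both arenes and the lactone ring are bought intact. The temporary 1,3-dithiane ring is closed first (step 1), the lactone ring is opened and re-closed once (step 4), and the dithiane ring is excised last (step 5).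

Key step: step 3

Assumption: 5-hydroxyfuran-2(5H)-one, the ring tautomer of (Z)-4-oxobut-2-enoic acid, is taken as purchasable; it is otherwise the product of dye-sensitised photooxygenation of furfural.

**Route**

Step 1
Reactants: 1 4-(benzyloxy)-3,5-dimethoxybenzaldehyde; 2 propane-1,3-dithiol
Product: 3 2-[4-(benzyloxy)-3,5-dimethoxyphenyl]-1,3-dithiane
Conditions: BF3·OEt2 (cat.), CH2Cl2, 0 °C → rt
Reagents that add atoms: none
Why: Lewis-acid-catalysed dithioacetalisation of an aryl aldehyde, to which the benzyl and methyl ethers are inert, installs the temporary ring that makes the benzylic carbon acidic.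

Step 2
Reactants: 4 5-hydroxyfuran-2(5H)-one; 5 (1R,2S,5R)-(−)-menthol
Product: 6 (5R)-5-{[(1R,2S,5R)-2-isopropyl-5-methylcyclohexyl]oxy}furan-2(5H)-one
Conditions: CSA (cat.), toluene, reflux (Dean–Stark); crystallisation from petroleum ether, mother liquor re-equilibrated with cat. CSA and recrystallised
Reagents that add atoms: none
Why: Acid-catalysed acetalisation of the cyclic pseudo-acid gives C5 epimers that interconvert under the acid, and the crystalline (5R) epimer is collected, so C5 is set by crystallisation-driven diastereomer selection with the menthyl group as the controlling element.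

Step 3
Reactants: 3 2-[4-(benzyloxy)-3,5-dimethoxyphenyl]-1,3-dithiane; 6 (5R)-5-(menthyloxy)furan-2(5H)-one; 7 3,4,5-trimethoxybenzyl bromide
Product: 10 (3R,4R,5R)-4-{2-[4-(benzyloxy)-3,5-dimethoxyphenyl]-1,3-dithian-2-yl}-5-{[(1R,2S,5R)-2-isopropyl-5-methylcyclohexyl]oxy}-3-(3,4,5-trimethoxybenzyl)dihydrofuran-2(3H)-one, via 2-lithio-2-aryl-1,3-dithiane 8 (not isolated), via lithium lactone enolate 9 (not isolated)
Conditions: 3, n-BuLi, THF, −78 → −30 °C; 6, THF, −78 °C; then 7, DMPU, −78 → −20 °C; aq. NH4Cl
Reagents that add atoms: n-butyllithium, [Li]CCCC (its lithium is carried by 8 and 9 and is lost from 10)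
Why: n-BuLi removes the C2–H of 3 to give the aryl- and sulfur-stabilised carbanion 8, an acyl-anion equivalent of aldehyde 1, which adds 1,4 to C4 of butenolide 6; the resulting lithium enolate 9 is C-alkylated at C3 by the benzylic bromide 7 in the same flask. The closest known reaction type is the tandem conjugate addition–enolate alkylation of lithiated 2-aryl-1,3-dithianes on butenolides, including its auxiliary-controlled form on 5-alkoxyfuran-2(5H)-ones. No ring is closed; the lactone ring is kept and the dithiane ring is carried as a temporary activating ring. C4 is controlled by the C5 menthyloxy group, the nucleophile entering the face anti to it (4,5-trans), and C3 is controlled by the new bulky C4 dithianyl group, the bromide entering anti to it (3,4-trans), so the single acetal stereocentre is relayed to both stereocentres of the target (3R,4R). The step needs 1,4- over 1,2-addition and C-monoalkylation before proton exchange or retro-Michael reaction; the soft, delocalised, hindered anion in THF at −78 °C should secure the first, and the reactive benzylic bromide with DMPU below −20 °C should secure the second.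

Step 4
Reactants: 10 (3R,4R,5R)-4-(2-aryl-1,3-dithian-2-yl)-5-(menthyloxy)-3-(3,4,5-trimethoxybenzyl)dihydrofuran-2(3H)-one
Product: 13 (3R,4R)-4-{2-[4-(benzyloxy)-3,5-dimethoxyphenyl]-1,3-dithian-2-yl}-3-(3,4,5-trimethoxybenzyl)dihydrofuran-2(3H)-one, via potassium 4-oxobutanoate salt 11 (not isolated), via 4-hydroxybutanoic acid 12 (not isolated)
Conditions: KOH (aq.), NaBH4, EtOH/THF, 0 °C → rt; then 2 M HCl, rt
Reagents that add atoms: potassium hydroxide, [K+].[OH-] (potassium and one carboxylate oxygen of 11; that oxygen stays in 12 and may remain as a lactone oxygen of 13)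
Why: Saponification of the pseudo-ester expels menthol and unveils the C5 aldehyde, which borohydride (stable in aqueous base) should reduce as it forms, and acidification closes the γ-lactone (pseudo-ester hydrolysis/borohydride reduction/lactonisation) without creating a stereocentre or touching C3 and C4.

Step 5
Reactants: 13 (3R,4R)-4-{2-[4-(benzyloxy)-3,5-dimethoxyphenyl]-1,3-dithian-2-yl}-3-(3,4,5-trimethoxybenzyl)dihydrofuran-2(3H)-one
Product: 14 (3R,4R)-4-(4-hydroxy-3,5-dimethoxybenzyl)-3-(3,4,5-trimethoxybenzyl)dihydrofuran-2(3H)-one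
Conditions: Raney Ni (W-2, excess), H2 (1 atm), EtOH, reflux
Reagents that add atoms: none
Why: Raney-nickel hydrogenolysis of both C–S bonds (Mozingo reduction) turns the dithiane carbon into the benzylic CH2 and should cleave the aryl benzyl ether in the same operation, under neutral conditions that leave the lactone, the methyl ethers and both stereocentres untouched.

**Compound list**

1 | 4-(benzyloxy)-3,5-dimethoxybenzaldehyde | COc1cc(C=O)cc(OC)c1OCc1ccccc1 | starting material
2 | propane-1,3-dithiol | SCCCS | starting material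
3 | 2-[4-(benzyloxy)-3,5-dimethoxyphenyl]-1,3-dithiane | COc1cc(cc(OC)c1OCc1ccccc1)C1SCCCS1 | intermediate
4 | 5-hydroxyfuran-2(5H)-one (racemic) | OC1OC(=O)C=C1 | starting material
5 | (1R,2S,5R)-(−)-menthol | CC(C)[C@@H]1CC[C@@H](C)C[C@H]1O | starting material
6 | (5R)-5-{[(1R,2S,5R)-2-isopropyl-5-methylcyclohexyl]oxy}furan-2(5H)-one | CC(C)[C@@H]1CC[C@@H](C)C[C@H]1O[C@@H]2OC(=O)C=C2 | intermediate
7 | 3,4,5-trimethoxybenzyl bromide | COc1cc(CBr)cc(OC)c1OC | starting material
8 | 2-lithio-2-[4-(benzyloxy)-3,5-dimethoxyphenyl]-1,3-dithiane | [Li]C1(SCCCS1)c2cc(OC)c(OCc3ccccc3)c(OC)c2 | intermediate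
9 | lithium (4R,5R)-4-{2-[4-(benzyloxy)-3,5-dimethoxyphenyl]-1,3-dithian-2-yl}-5-(menthyloxy)-4,5-dihydrofuran-2-olate | CC(C)[C@@H]1CC[C@@H](C)C[C@H]1O[C@@H]2OC(O[Li])=C[C@H]2C3(SCCCS3)c4cc(OC)c(OCc5ccccc5)c(OC)c4 | intermediate
10 | (3R,4R,5R)-4-{2-[4-(benzyloxy)-3,5-dimethoxyphenyl]-1,3-dithian-2-yl}-5-{[(1R,2S,5R)-2-isopropyl-5-methylcyclohexyl]oxy}-3-(3,4,5-trimethoxybenzyl)dihydrofuran-2(3H)-one | CC(C)[C@@H]1CC[C@@H](C)C[C@H]1O[C@@H]2OC(=O)[C@H](Cc3cc(OC)c(OC)c(OC)c3)[C@H]2C4(SCCCS4)c5cc(OC)c(OCc6ccccc6)c(OC)c5 | intermediate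
11 | potassium (2R,3R)-3-{2-[4-(benzyloxy)-3,5-dimethoxyphenyl]-1,3-dithian-2-yl}-4-oxo-2-(3,4,5-trimethoxybenzyl)butanoate | [K+].[O-]C(=O)[C@H](Cc1cc(OC)c(OC)c(OC)c1)[C@H](C=O)C2(SCCCS2)c3cc(OC)c(OCc4ccccc4)c(OC)c3 | intermediate
12 | (2R,3R)-3-{2-[4-(benzyloxy)-3,5-dimethoxyphenyl]-1,3-dithian-2-yl}-4-hydroxy-2-(3,4,5-trimethoxybenzyl)butanoic acid | OC(=O)[C@H](Cc1cc(OC)c(OC)c(OC)c1)[C@H](CO)C2(SCCCS2)c3cc(OC)c(OCc4ccccc4)c(OC)c3 | intermediate
13 | (3R,4R)-4-{2-[4-(benzyloxy)-3,5-dimethoxyphenyl]-1,3-dithian-2-yl}-3-(3,4,5-trimethoxybenzyl)dihydrofuran-2(3H)-one | O=C1OC[C@H](C2(SCCCS2)c3cc(OC)c(OCc4ccccc4)c(OC)c3)[C@H]1Cc5cc(OC)c(OC)c(OC)c5 | intermediate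
14 | (3R,4R)-4-(4-hydroxy-3,5-dimethoxybenzyl)-3-(3,4,5-trimethoxybenzyl)dihydrofuran-2(3H)-one | COc1cc(C[C@H]2COC(=O)[C@@H]2Cc2cc(OC)c(OC)c(OC)c2)cc(OC)c1O | target

**Step count and risks**

Total step count: 5. Longest linear sequence: 4 steps (step 1 or step 2, then steps 3, 4 and 5).

Steps most likely to fail:

1. Step 3. The hindered enolate may be trapped too slowly, so that proton exchange or retro-Michael reaction returns unalkylated material, alongside some 1,2-addition. The fallback separates the two bond formations. It sets out from 3 and 6: the conjugate addition of 8 to 6 is quenched at −78 °C with NH4Cl to give the mono-adduct (4R,5R)-4-{2-[4-(benzyloxy)-3,5-dimethoxyphenyl]-1,3-dithian-2-yl}-5-(menthyloxy)dihydrofuran-2(3H)-one F1, which can be purified. Its enolate is then generated on its own with LDA in THF/DMPU at −78 °C and alkylated by 7 anti to the C4 group. The route is rejoined at 10.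

2. Step 4. The open-chain aldehyde may enolise in base before hydride arrives, which would erode the C4 configuration or open the dithiane by β-elimination of thiolate. The fallback removes the auxiliary under acid instead. It sets out from 10: 2 M HCl in 1,4-dioxane at 60 °C should hydrolyse the menthyl acetal to the lactol (3R,4R)-4-{2-[4-(benzyloxy)-3,5-dimethoxyphenyl]-1,3-dithian-2-yl}-5-hydroxy-3-(3,4,5-trimethoxybenzyl)dihydrofuran-2(3H)-one F2 (C5 epimers). Its ring-opened aldehyde form is reduced by NaBH4 in EtOH/aq. NaHCO3 at 0 °C, and acidification closes the lactone. The route is rejoined at 13.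

3. Step 5. Hydrogenolysis of the benzyl ether may stay incomplete, or material may be lost or over-reduced on the large excess of nickel. The fallback avoids nickel. It sets out from 13: S-methylation/hydrolysis of the dithiane (MeI, CaCO3, MeCN/H2O, 50 °C) should give the aryl ketone (3R,4R)-4-[4-(benzyloxy)-3,5-dimethoxybenzoyl]-3-(3,4,5-trimethoxybenzyl)dihydrofuran-2(3H)-one F3. Hydrogenation over Pd/C in AcOH with a trace of HClO4 should then remove the benzyl ether and deoxygenate the benzylic ketone through the p-hydroxybenzylic alcohol, the trans arrangement being the thermodynamically preferred one at the epimerisable C4. The route is rejoined at 14.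

**Further compounds**

F1 | step 3 | (4R,5R)-4-{2-[4-(benzyloxy)-3,5-dimethoxyphenyl]-1,3-dithian-2-yl}-5-{[(1R,2S,5R)-2-isopropyl-5-methylcyclohexyl]oxy}dihydrofuran-2(3H)-one | CC(C)[C@@H]1CC[C@@H](C)C[C@H]1O[C@@H]2OC(=O)C[C@H]2C3(SCCCS3)c4cc(OC)c(OCc5ccccc5)c(OC)c4
F2 | step 4 | (3R,4R)-4-{2-[4-(benzyloxy)-3,5-dimethoxyphenyl]-1,3-dithian-2-yl}-5-hydroxy-3-(3,4,5-trimethoxybenzyl)dihydrofuran-2(3H)-one (C5 epimers) | OC1OC(=O)[C@H](Cc2cc(OC)c(OC)c(OC)c2)[C@H]1C3(SCCCS3)c4cc(OC)c(OCc5ccccc5)c(OC)c4
F3 | step 5 | (3R,4R)-4-[4-(benzyloxy)-3,5-dimethoxybenzoyl]-3-(3,4,5-trimethoxybenzyl)dihydrofuran-2(3H)-one | O=C1OC[C@H](C(=O)c2cc(OC)c(OCc3ccccc3)c(OC)c2)[C@H]1Cc4cc(OC)c(OC)c(OC)c4
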